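The route rests on cutting ring B of the eudesmane core at C5–C6 and C9–C10. Ring B carries the imprint of a 1-oxy-2-alkyl diene added to a methylquinone: O6 on C6 beside the fusion carbon C5, isopropyl on C7, the methyl-bearing quaternary C10, and oxygen on C1 and C4 of ring A. One enantioselective Diels–Alder reaction between 2-methoxy-5-methyl-1,4-benzoquinone and (1E)-2-isopropyl-1-(triisopropylsilyloxy)buta-1,3-diene closes ring B, makes both bonds and sets C10, C5 and C6. The folded cis adduct then guides hydrogen to C7, C5 is inverted while C1 is ketalised, and methylenation, dihydroxylation, orthoester exchange and C1 reduction complete the cage.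

Key step: step 4

Convention: eudesmane numbering is used throughout; "methyl face" is the face of the decalin that carries the C10 methyl, "opposite face" is the other one.
Assumption: (R)-BINOL is taken as the antipode that leads to the enantiomer drawn; should the sense of induction be the opposite one, (S)-BINOL is used and nothing else changes.

Step 1
Reactants: 1 isovaleraldehyde; 2 cyclohexylamine
Product: 3 N-(3-methylbutylidene)cyclohexanamine (E-aldimine)
Conditions: 4 Å MS, Et2O, 0 °C → rt; distillation
Reagents that add atoms: none
Why: Imine formation from an aldehyde and a primary amine masks this carbonyl, so that only this partner can later act as the nucleophile of the crossed aldol.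

Step 2
Reactants: 3 N-(3-methylbutylidene)cyclohexanamine; 4 acetaldehyde
Product: 7 (E)-2-isopropylbut-2-enal, via lithium aza-enolate 5 (not isolated), via lithium aldolate 6 (not isolated)
Conditions: LiN(iPr)2, THF, −78 → 0 °C; 4, −78 °C; aq. oxalic acid, reflux
Reagents that add atoms: water, O
Why: Directed aza-enolate aldol condensation: LiN(iPr)2 deprotonates only the carbon alpha to the imine, the aza-enolate adds to acetaldehyde without self-condensation of either aldehyde, and hot aqueous oxalic acid hydrolyses the imine and dehydrates the aldol to the more stable E-enal.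

Step 3
Reactants: 7 (E)-2-isopropylbut-2-enal
Product: 8 (1E)-2-isopropyl-1-(triisopropylsilyloxy)buta-1,3-diene
Conditions: TIPSOTf, Et3N, CH2Cl2, 0 °C → rt
Reagents that add atoms: triisopropylsilyl triflate, CC(C)[Si](OS(=O)(=O)C(F)(F)F)(C(C)C)C(C)C
Why: Silyl dienol ether formation by soft vinylogous enolisation: O-silylation of the s-trans enal and loss of a proton from the only acidic gamma CH3 group should give chiefly the 1E diene, and the TIPS group is chosen because it withstands the Lewis acid of step 4 and the acid of step 7.

Step 4
Reactants: 8 (1E)-2-isopropyl-1-(triisopropylsilyloxy)buta-1,3-diene; 9 2-methoxy-5-methyl-1,4-benzoquinone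
Product: 10 cis-adduct 3-methoxy-6-(triisopropylsilyloxy)-15-noreudesma-2,7-diene-1,4-dione (H5 cis to the C10 methyl; O6 on the opposite face)
Conditions: (R)-BINOL (30 mol %), TiCl2(OiPr)2 (30 mol %), 4 Å MS, toluene, −60 → −20 °C
Reagents that add atoms: none
Why: A concerted but asynchronous normal-demand [4+2] cycloaddition joins the electron-rich dienol ether to the quinone, which is held on tetravalent titanium as a five-membered chelate through the methoxy oxygen and the neighbouring carbonyl oxygen; the closest known reaction type is the BINOL–titanium-catalysed enantioselective quinone Diels–Alder reaction. Ring B closes in an intermolecular six-centre suprafacial–suprafacial mode, with C9–C10 bonding running ahead of C5–C6 bonding. C10 and C5 emerge cis because the ring alkene of the quinone adds suprafacially, C6 is fixed relative to them by the E geometry of the dienol ether together with the endo placement of ring A (O6 anti to H5 and to the C10 methyl), and the absolute sense comes from the BINOL ligand, which shields one face of the bound quinone. Site selectivity is secured by the methoxy group, which turns its own C=C into a vinylogous ester and leaves the methyl-bearing C=C as the dienophile. Regioselectivity follows because the chelated carbonyl (the future C4) is the stronger acceptor, so its beta carbon, the methyl-bearing one, takes the nucleophilic CH2 terminus of the diene. Any 1Z dienol ether cannot reach the s-cis form and stays behind.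

Step 5
Reactants: 10 cis-adduct
Product: 12 cis-6-(triisopropylsilyloxy)-15-noreudesm-7-ene-1,4-dione, via 3-methoxy-1,4-dione 11 (not isolated)
Conditions: SmI2 (4.5 equiv), THF–MeOH, −78 → 0 °C
Reagents that add atoms: none
Why: Single-electron reduction by divalent samarium first saturates the ene-dione C2=C3 and then cleaves the C3–OMe bond alpha to the C4 ketone (reductive cleavage of an alpha-alkoxy ketone) under cold neutral conditions that leave C5, the allylic silyl ether and C7=C8 untouched.

Step 6
Reactants: 12 cis-6-(triisopropylsilyloxy)-15-noreudesm-7-ene-1,4-dione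
Product: 13 cis-6-(triisopropylsilyloxy)-15-noreudesmane-1,4-dione (isopropyl cis to O6; both on the opposite face)
Conditions: H2 (10 bar), 5% Rh/Al2O3, EtOAc, rt
Reagents that add atoms: none
Why: Heterogeneous catalytic hydrogenation: in the folded cis-decalin the opposite face of C7=C8 is covered by ring A and by the pseudo-axial silyloxy group, so hydrogen arrives on the open convex methyl face and pushes the isopropyl group cis to O6, while rhodium avoids allylic C–O hydrogenolysis and alkene migration.

Step 7
Reactants: 13 cis-6-(triisopropylsilyloxy)-15-noreudesmane-1,4-dione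
Product: 15 trans-1,1-ethylenedioxy-6-(triisopropylsilyloxy)-15-noreudesman-4-one (H5 on the opposite face), via trans-dione 14 (not isolated)
Conditions: HOCH2CH2OH (10 equiv), p-TsOH·H2O (0.1 equiv), benzene, reflux, azeotropic removal of water
Reagents that add atoms: ethylene glycol, OCCO
Why: Acid-catalysed enolisation equilibrates C5 while ketalisation with removal of water drains the mixture: only the trans isomer offers an open carbonyl (C1, an ordinary angular-methyl decalin-1-one), C4 is held back by the 1,3-diaxial C10 methyl and the peri silyl ether, and a C1 ketal of the cis isomer would press a ketal oxygen against the axial silyloxy group or C4 against the isopropyl group, so the trans C1 mono-ketal should be the sink and C5 is set by equilibrium.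

Step 8
Reactants: 15 trans-1,1-ethylenedioxy-6-(triisopropylsilyloxy)-15-noreudesman-4-one
Product: 16 trans-1,1-ethylenedioxy-6-(triisopropylsilyloxy)eudesm-4(15)-ene
Conditions: Ph3PCH3Br (3 equiv), KOtBu (2.8 equiv), toluene, rt → 60 °C
Reagents that add atoms: methyltriphenylphosphonium bromide, C[P+](c1ccccc1)(c1ccccc1)c1ccccc1.[Br-]
Why: Wittig methylenation of the only free carbonyl: the ylide reaches C4 along the equatorial trajectory on the opposite face, C5 cannot drift back because the cis ketal is far more strained, and the equatorial C6–O bond lies in the enolate plane so that beta-elimination is stereoelectronically disfavoured.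

Step 9
Reactants: 16 trans-1,1-ethylenedioxy-6-(triisopropylsilyloxy)eudesm-4(15)-ene
Product: 17 trans-1,1-ethylenedioxy-6-(triisopropylsilyloxy)eudesmane-4,15-diol (O4 equatorial on the opposite face; C15 axial on the methyl face)
Conditions: OsO4 (5 mol %), N-methylmorpholine N-oxide, acetone–H2O, rt
Reagents that add atoms: OsO4 (catalytic oxygen carrier), O=[Os](=O)(=O)=O; N-methylmorpholine N-oxide, C[N+]1([O-])CCOCC1; water, O
Why: Catalytic syn-dihydroxylation: the axial C10 methyl blocks the methyl face of the exocyclic alkene, so osmium adds from the equatorial side and should give equatorial O4 next to O6 and an axial CH2OH group, which is the C4 configuration of the target.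

Step 10
Reactants: 17 trans-1,1-ethylenedioxy-6-(triisopropylsilyloxy)eudesmane-4,15-diol
Product: 18 4,6,15-trihydroxyeudesman-1-one (trans-fused; O4 and O6 equatorial; isopropyl axial)
Conditions: 48% aq. HF, MeCN, rt → 40 °C
Reagents that add atoms: water, O
Why: Fluoride-driven desilylation and acid hydrolysis of the dioxolane take place in one operation, and no stereocentre is at risk because C5 is no longer alpha to a carbonyl group and C10 is quaternary.

Step 11
Reactants: 19 (E)-cinnamonitrile
Product: 20 methyl (E)-cinnamimidate hydrochloride
Conditions: MeOH (1.1 equiv), HCl (g), Et2O, 0 °C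
Reagents that add atoms: methanol, CO; hydrogen chloride, Cl
Why: Pinner reaction: the HCl-activated nitrile takes up one methanol and the imidate salt crystallises, conjugate addition to the beta-phenyl alkene being slow.

Step 12
Reactants: 20 methyl (E)-cinnamimidate hydrochloride
Product: 21 trimethyl (E)-orthocinnamate
Conditions: MeOH (excess), hexane, rt
Reagents that add atoms: methanol, CO
Why: Alcoholysis of the imidate salt (second stage of the Pinner orthoester synthesis) gives the orthoester while NH4Cl precipitates, and the E alkene is not touched.

Step 13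
Reactants: 18 4,6,15-trihydroxyeudesman-1-one; 21 trimethyl (E)-orthocinnamate
Product: 22 1-oxoeudesmane-4,6,15-triyl (E)-orthocinnamate (2,7,8-trioxabicyclo[3.2.1]octane cage)
Conditions: 21 (1.2 equiv), camphorsulfonic acid (5 mol %), 4 Å MS, CH2Cl2, rt
Reagents that add atoms: none
Why: Acid-catalysed transorthoesterification: O15, O4 and O6, held within reach of one carbon by the rigid trans-decalin, replace the three methoxy groups stepwise through dialkoxycarbenium ions, the configuration of the orthoester carbon is dictated by the cage, uptake of methanol by the sieves drives the equilibrium, and the hindered C1 ketone stays out of the exchange.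

Step 14
Reactants: 22 1-oxoeudesmane-4,6,15-triyl (E)-orthocinnamate
Product: 23 target CNP0190302.1
Conditions: NaBH4, MeOH–CH2Cl2, −20 → 0 °C
Reagents that add atoms: none
Why: Ketone reduction with NaBH4: the small hydride attacks C1 axially from the opposite face and should give the equatorial alcohol cis to the C10 methyl, while the basic medium leaves the orthoester and the styryl alkene intact.

Compound list
1 | isovaleraldehyde | CC(C)CC=O | starting material
2 | cyclohexylamine | NC1CCCCC1 | starting material
3 | N-(3-methylbutylidene)cyclohexanamine | CC(C)C/C=N/C1CCCCC1 | intermediate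
4 | acetaldehyde | CC=O | starting material
5 | lithium aza-enolate of 3 (not isolated) | [Li]N(C=CC(C)C)C1CCCCC1 | intermediate
6 | lithium aldolate, 3-(lithiooxy)-2-isopropylbutylidene imine, diastereomer mixture (not isolated) | [Li]OC(C)C(C(C)C)C=NC1CCCCC1 | intermediate
7 | (E)-2-isopropylbut-2-enal | C/C=C(/C=O)C(C)C | intermediate
8 | (1E)-2-isopropyl-1-(triisopropylsilyloxy)buta-1,3-diene | C=C/C(C(C)C)=C/O[Si](C(C)C)(C(C)C)C(C)C | intermediate
9 | 2-methoxy-5-methyl-1,4-benzoquinone | COC1=CC(=O)C(C)=CC1=O | starting material
10 | cis-adduct, 3-methoxy-6-(triisopropylsilyloxy)-15-noreudesma-2,7-diene-1,4-dione; H5 cis to C10-CH3, O6 trans to both | CC(C)C1=CC[C@]2(C)C(=O)C=C(OC)C(=O)[C@@H]2[C@@H]1O[Si](C(C)C)(C(C)C)C(C)C | intermediate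
11 | 3-methoxy-1,4-dione, C3 epimers (not isolated) | CC(C)C1=CC[C@]2(C)C(=O)CC(OC)C(=O)[C@@H]2[C@@H]1O[Si](C(C)C)(C(C)C)C(C)C | intermediate
12 | cis-6-(triisopropylsilyloxy)-15-noreudesm-7-ene-1,4-dione | CC(C)C1=CC[C@]2(C)C(=O)CCC(=O)[C@@H]2[C@@H]1O[Si](C(C)C)(C(C)C)C(C)C | intermediate
13 | cis-6-(triisopropylsilyloxy)-15-noreudesmane-1,4-dione; isopropyl cis to O6 | CC(C)[C@@H]1CC[C@]2(C)C(=O)CCC(=O)[C@@H]2[C@@H]1O[Si](C(C)C)(C(C)C)C(C)C | intermediate
14 | trans-dione, C5 epimer of 13 (not isolated) | CC(C)[C@@H]1CC[C@]2(C)C(=O)CCC(=O)[C@H]2[C@@H]1O[Si](C(C)C)(C(C)C)C(C)C | intermediate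
15 | trans-1,1-ethylenedioxy-6-(triisopropylsilyloxy)-15-noreudesman-4-one | CC(C)[C@@H]1CC[C@]2(C)C3(CCC(=O)[C@H]2[C@@H]1O[Si](C(C)C)(C(C)C)C(C)C)OCCO3 | intermediate
16 | trans-1,1-ethylenedioxy-6-(triisopropylsilyloxy)eudesm-4(15)-ene | CC(C)[C@@H]1CC[C@]2(C)C3(CCC(=C)[C@H]2[C@@H]1O[Si](C(C)C)(C(C)C)C(C)C)OCCO3 | intermediate
17 | trans-1,1-ethylenedioxy-6-(triisopropylsilyloxy)eudesmane-4,15-diol; O4 equatorial, C15 axial | CC(C)[C@@H]1CC[C@]2(C)C3(CC[C@@](O)(CO)[C@H]2[C@@H]1O[Si](C(C)C)(C(C)C)C(C)C)OCCO3 | intermediate
18 | 4,6,15-trihydroxyeudesman-1-one | CC(C)[C@@H]1CC[C@]2(C)C(=O)CC[C@@](O)(CO)[C@H]2[C@@H]1O | intermediate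
19 | (E)-cinnamonitrile | N#C/C=C/c1ccccc1 | starting material
20 | methyl (E)-cinnamimidate hydrochloride | COC(=[NH2+])/C=C/c1ccccc1.[Cl-] | intermediate
21 | trimethyl (E)-orthocinnamate | COC(OC)(OC)/C=C/c1ccccc1 | intermediate
22 | 1-oxoeudesmane-4,6,15-triyl (E)-orthocinnamate | CC(C)[C@@H]1CC[C@@]2(C)[C@@H]3[C@@H]1O[C@]1(/C=C/c4ccccc4)OC[C@@]3(CCC2=O)O1 | intermediate
23 | CNP0190302.1 | CC(C)[C@@H]1CC[C@@]2(C)[C@@H]3[C@@H]1O[C@]1(/C=C/c4ccccc4)OC[C@@]3(CC[C@@H]2O)O1 | target

Total step count: 14. Longest linear sequence: 12 (steps 1–10, 13, 14).

Steps most likely to fail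

Step 7. Four things may go wrong.
- Enolisation toward C5 may be too slow, because in the favoured cis conformer H5 lies close to the plane of the C4 carbonyl.
- The trans ketone is the less stable epimer before ketalisation (axial isopropyl, peri O4/O6 contact).
- The silyl ether may be lost, after which O6 would add to C1 and lock the cis series.
- C4 may ketalise in place of C1.

Fallback, kinetic instead of thermodynamic control: the fallback sets out from 13.
- Ring A of 13 is dehydrogenated with IBX (DMSO, 70 °C) to the cis ene-dione F2, whose only acidic hydrogen is H5.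
- F2 is deprotonated completely with KN(SiMe3)2 (THF, −78 °C). The planar extended enolate is quenched cold with AcOH, and the proton is expected on the face away from the perpendicular C10 methyl, giving the trans ene-dione F3.
- F3 is reduced at once with Zn/AcOH to 14.
- 14 is ketalised under aprotic, non-equilibrating conditions (Me3SiOCH2CH2OSiMe3, cat. Me3SiOTf, CH2Cl2, −78 °C), and the route is rejoined at 15.

Step 4. Facial or endo selectivity may be poor. The Lewis acid may also strip the silyl group and divert the pair into a Mukaiyama–Michael addition.

Fallback, resolution instead of catalyst control: 8 and 9 are heated without any Lewis acid (toluene, 70 °C). The unchelated future C4 carbonyl is still the stronger acceptor, so site, regio- and endo preferences are unchanged. This gives 10 together with the mirror-image adduct F1. The enantiomers are separated by preparative chromatography on a chiral stationary phase, and the route is rejoined at 10.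

Step 13. Closure may stop at the hindered tertiary O4. The released methanol may ketalise C1, the product may hydrolyse during work-up, or reagent 21 may be hard to obtain pure.

Fallback, orthoester from an ester instead of by exchange (steps 11 and 12 are then not needed): the fallback sets out from 18.
- The primary C15 hydroxyl of 18 is acylated selectively with cinnamoyl chloride (2,4,6-collidine, CH2Cl2, −20 °C) to the 15-O-cinnamate F4.
- F4 is closed by acid-catalysed cyclodehydration (camphorsulfonic acid, benzene, reflux, azeotropic removal of water). O4 adds to the ester carbonyl and O6 displaces the ortho-acid hydroxyl, and the route is rejoined at 22.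

Further compounds
F1 | step 4 | mirror-image adduct (ent-10) | CC(C)C1=CC[C@@]2(C)C(=O)C=C(OC)C(=O)[C@H]2[C@H]1O[Si](C(C)C)(C(C)C)C(C)C
F2 | step 7 | cis-6-(triisopropylsilyloxy)-15-noreudesm-2-ene-1,4-dione | CC(C)[C@@H]1CC[C@]2(C)C(=O)C=CC(=O)[C@@H]2[C@@H]1O[Si](C(C)C)(C(C)C)C(C)C
F3 | step 7 | trans-6-(triisopropylsilyloxy)-15-noreudesm-2-ene-1,4-dione | CC(C)[C@@H]1CC[C@]2(C)C(=O)C=CC(=O)[C@H]2[C@@H]1O[Si](C(C)C)(C(C)C)C(C)C
F4 | step 13 | 15-O-(E)-cinnamoyl-4,6,15-trihydroxyeudesman-1-one | CC(C)[C@@H]1CC[C@]2(C)C(=O)CC[C@@](O)(COC(=O)/C=C/c3ccccc3)[C@H]2[C@@H]1O
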